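# Total synthesis proposal for CNP0319155.1 by anionic oxy-Cope ring expansion

Remarks on the chemistry: germacrane numbering is used for all ten-membered-ring compounds and for the atoms of their precursors (ring C1–C10, lactone carbons C11–C13, C14 on C10, C15 on C4). The ligand enantiomer in step 4 is assigned by analogy with additions to cyclohex-2-enone; if the facial sense is opposite for 4, the antipodal ligand is used.

## Analysis of the target

The target is a heliangolide: a ten-membered carbocycle (C1–C10) trans-fused at C6–C7 to an α-methylene-γ-butyrolactone (O on C6, C11=C13 exocyclic). The ring holds a Z trisubstituted olefin C4=C5 and a trans epoxide at C1–C10, which is the oxidised form of an E olefin. There are six stereocentres, (1R,3S,6R,7R,8R,10R). C6, C7 and C8 are contiguous (6α-O, 7α-H, 8β-O), while C3 (3β-OAc) and the epoxide carbons are separated from them by sp2 carbons. Three oxygens must end up differentiated: acetate on C3, methacrylate on C8 and a free primary allylic alcohol on C15. The sensitive groups are the exo-methylene lactone and the methacrylate (Michael acceptors), the acetate next to a free 1,3-related hydroxyl (acyl migration), and the 1(10)-epoxide (acid-induced transannular cyclisation). The difficulty is a conformationally mobile medium ring with two stereodefined trisubstituted C=C units and stereocentres that cannot all be relayed from one another through a rigid frame. The feature that invites the strategy is the array C6(O)–C7–C8(O)–C9–C10=C1 (epoxide read as E olefin), flanked at C6 by the Z C4=C5 bond. This is exactly the product pattern of an oxy-Cope ring expansion of a 1,2-dialkenylcyclohex-2-en-1-ol, in which C1–C6 is the ring bond that is cut and C4=C5 is the endocyclic olefin of the six-membered ring.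

## Retrosynthetic reasoning

29 to 28: the epoxide is removed last. The C1=C10 olefin is the only electron-rich double bond of 28 (C4=C5 carries three allylic oxygens), and the acid-labile epoxide then sees no further step.

28 to 24: the esters and the free C15 hydroxyl are traced to three differently masked oxygens: a silyl ether on O15, a free hydroxyl on C3 and a 4-methoxybenzyl ether on O8. The strongly basic α-methylenation has to come before both acylations, so 24 already holds the exo-methylene lactone.

24 to 18: the C11=C13 bond is cut (aminomethylation and elimination of a lactone enolate), then the lactone C12–O6 bond and the C6–H bond. This leads to the γ-keto ester 18, whose C7 stereocentre directs hydride delivery to C6.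

18 to 15 (key disconnection): the C8–C9 bond and the C7–C11 bond are cut and the C1–C6 bond is reconnected. The forward step is an anionic oxy-Cope ring expansion of 15, with trapping of the resulting C6–C7 enolate by a haloacetate. The cut is made here because the precursor is a simple cyclohexenol, and one operation builds the ten-membered ring, the E C1=C10 bond, the C8 centre by chirality transfer from C1, and the C7 centre. The Z C4=C5 geometry is free because it is a ring olefin of 15.

15 to 8 and 12: the C6–C7 bond is cut to the enone 8 and the Z β-alkoxyvinyl bromide 12. The forward 1,2-addition has to place the vinyl group trans to the isopropenyl group, and the Z geometry of 12 is what makes C8 come out 8β.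

8 to 4: the C1–C10 bond is cut. The isopropenyl group is added by asymmetric conjugate addition to the quinone monoketal 4, which already holds all three ring oxygens (O3, O6, O15) at the right carbons. C3 then follows from C1 by 1,3-cis-selective reduction (5 to 6), and the ketal is opened to the C6 ketone only after O3 is protected (7 to 8).

4 to 1 and 12 to 9: the dienone comes from oxidative dearomatisation of the phenol 2, made from aldehyde 1. The vinyl bromide comes from alcohol 9 by vinylation to 10 and bromination–dehydrobromination.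

## Alternatives that were turned down

Alternative 1: the textbook disconnection cuts C6–C7 together with the lactone C12–O bond. The forward key step is an intramolecular Nozaki–Hiyama–Kishi or Barbier allylation of the seco-aldehyde A1 (CrCl2 or zinc), which closes the ten-membered ring and the lactone in one operation. It was turned down for these reasons:
- A1 is an open chain that must already hold both trisubstituted olefins, the C3 and C8 stereocentres from separate asymmetric steps, and a Z enal that isomerises easily to E through its dienol.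
- Most of the step count is therefore spent before any ring exists.
- The C6/C7 pair is set under remote induction from C8 in a high-dilution macrocyclisation of uncertain facial bias.

Alternative 2: C6–C7 is cut as a [2,3]-Wittig ring contraction of the thirteen-membered diallyl ether A2 (O bridging C6 and C13), which would give the C6 hydroxyl and the C11=C13 methylene directly. It was turned down for these reasons:
- A2 needs the same acyclic effort plus a thirteen-membered etherification.
- The α-oxy allyl anion at C6 is conjugated through C4=C5 to the C3 silyloxy group, which invites 1,4-elimination.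
- A competing [1,2] shift is likely.
- C12 would still have to be oxidised to the carboxyl level over several steps.

Alternative 3: the C1=C10 bond is cut as a ring-closing metathesis of the diene A3 (second-generation Grubbs catalyst) on a preformed lactone. It was turned down for these reasons:
- A trisubstituted E olefin in a strained ten-membered ring is the least favourable metathesis case; oligomers and the Z isomer are expected.
- The exo-methylene lactone and the C4=C5 bond would have to be kept out of the catalyst's reach.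
- All stereocentres would again have to be set one by one on an open chain.

Key step: step 11

## Route

Step 1
Reactants: 1 2-hydroxy-5-methoxybenzaldehyde
Product: 2 2-(hydroxymethyl)-4-methoxyphenol
Conditions: NaBH4, MeOH, 0 °C
Reagents that add atoms: none
Why: Chemoselective borohydride reduction of an aryl aldehyde; the carbon becomes C15.

Step 2
Reactants: 2 2-(hydroxymethyl)-4-methoxyphenol
Product: 3 2-(hydroxymethyl)-4,4-dimethoxycyclohexa-2,5-dien-1-one
Conditions: PhI(OAc)2, MeOH, 0 °C
Reagents that add atoms: methanol, CO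
Why: Oxidative dearomatisation of a 4-methoxyphenol to the quinone monoketal; methanol adds para to the phenol oxygen, which fixes the ketone (future O3) and the ketal (future C6 ketone) without ambiguity.

Step 3
Reactants: 3 2-(hydroxymethyl)-4,4-dimethoxycyclohexa-2,5-dien-1-one
Product: 4 2-[(tert-butyldiphenylsilyloxy)methyl]-4,4-dimethoxycyclohexa-2,5-dien-1-one
Conditions: TBDPSCl, imidazole, DMF, 0 °C → rt
Reagents that add atoms: tert-butyl(chloro)diphenylsilane, CC(C)(C)[Si](Cl)(c1ccccc1)c1ccccc1
Why: Silylation of the only hydroxyl; the robust silyl ether carries O15 to the penultimate step.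

Step 4
Reactants: 4 2-[(tert-butyldiphenylsilyloxy)methyl]-4,4-dimethoxycyclohexa-2,5-dien-1-one
Product: 5 (5S)-2-[(tert-butyldiphenylsilyloxy)methyl]-4,4-dimethoxy-5-(prop-1-en-2-yl)cyclohex-2-en-1-one
Conditions: [Rh(cod)OH]2 (2.5 mol %), (S)-BINAP (6 mol %), isopropenyl-B(pin) (2 equiv), dioxane/H2O 10:1, 40 °C
Reagents that add atoms: isopropenylboronic acid pinacol ester, CC(=C)B1OC(C)(C)C(C)(C)O1
Why: Rhodium-catalysed asymmetric conjugate addition of an alkenylboron reagent, a reaction type known for quinone monoketals and cyclohexenones; the unsubstituted enone C=C reacts in preference to the α-substituted one, and the ligand should set the isopropenyl-bearing centre (future C1) as S.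

Step 5
Reactants: 5 (5S)-2-[(tert-butyldiphenylsilyloxy)methyl]-4,4-dimethoxy-5-(prop-1-en-2-yl)cyclohex-2-en-1-one
Product: 6 (1S,5S)-2-[(tert-butyldiphenylsilyloxy)methyl]-4,4-dimethoxy-5-(prop-1-en-2-yl)cyclohex-2-en-1-ol
Conditions: NaBH4, CeCl3·7H2O, MeOH, −78 °C
Reagents that add atoms: none
Why: Luche 1,2-reduction of a carvone-type enone; hydride should enter anti to the isopropenyl group, as in the carvone to cis-carveol reduction, to give the 1,3-cis alcohol (future 3β-O, S).

Step 6
Reactants: 6 (1S,5S)-2-[(tert-butyldiphenylsilyloxy)methyl]-4,4-dimethoxy-5-(prop-1-en-2-yl)cyclohex-2-en-1-ol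
Product: 7 tert-butyl{[(4S,6S)-3,3-dimethoxy-4-(prop-1-en-2-yl)-6-(triethylsilyloxy)cyclohex-1-en-1-yl]methoxy}diphenylsilane
Conditions: TESCl, imidazole, DMF, 0 °C
Reagents that add atoms: chlorotriethylsilane, CC[Si](Cl)(CC)CC
Why: Standard silylation; the triethylsilyl ether tolerates the organometallic and basic steps and is planned to fall off under the acidic lactonisation of step 12.

Step 7
Reactants: 7 tert-butyl{[(4S,6S)-3,3-dimethoxy-4-(prop-1-en-2-yl)-6-(triethylsilyloxy)cyclohex-1-en-1-yl]methoxy}diphenylsilane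
Product: 8 (4S,6S)-3-[(tert-butyldiphenylsilyloxy)methyl]-6-(prop-1-en-2-yl)-4-(triethylsilyloxy)cyclohex-2-en-1-one
Conditions: SiO2, 10 % aq. oxalic acid, CH2Cl2, rt
Reagents that add atoms: water, O
Why: Mild hydrolysis of an allylic dimethyl ketal on wet acidic silica, conditions under which silyl ethers survive; the cis-1,3 (diequatorial) arrangement of the substituents is the stable one, so C1 is not at risk.

Step 8
Reactants: 9 4-methoxybenzyl alcohol
Product: 10 4-methoxybenzyl vinyl ether
Conditions: Pd(OAc)2 (2 mol %), 1,10-phenanthroline, ethyl vinyl ether (excess), CH2Cl2, rt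
Reagents that add atoms: ethyl vinyl ether, C=COCC
Why: Palladium-catalysed transfer vinylation of a primary alcohol, driven by the excess of ethyl vinyl ether.

Step 9
Reactants: 10 4-methoxybenzyl vinyl ether
Product: 12 (Z)-1-bromo-2-(4-methoxybenzyloxy)ethene, via dibromide 11 (not isolated)
Conditions: Br2, CH2Cl2, −78 °C; then i-Pr2NEt, −78 → 40 °C
Reagents that add atoms: bromine, BrBr
Why: Bromine addition to the enol ether followed by loss of HBr through the α-bromo ether, the classical route to cis-β-bromovinyl ethers; the Z isomer is the favoured one and any E isomer is removed by chromatography on base-washed silica.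

Step 10
Reactants: 12 (Z)-1-bromo-2-(4-methoxybenzyloxy)ethene; 8 (4S,6S)-3-[(tert-butyldiphenylsilyloxy)methyl]-6-(prop-1-en-2-yl)-4-(triethylsilyloxy)cyclohex-2-en-1-one
Product: 15 (1S,4S,6S)-3-[(tert-butyldiphenylsilyloxy)methyl]-1-[(Z)-2-(4-methoxybenzyloxy)ethenyl]-6-(prop-1-en-2-yl)-4-(triethylsilyloxy)cyclohex-2-en-1-ol, via vinyllithium 13 (not isolated), via organocerium reagent 14 (not isolated)
Conditions: 12, t-BuLi (2 equiv), Et2O, −78 °C; CeCl3 (anhydrous), THF, −78 °C; then 8, −78 °C; aq. NaHCO3
Reagents that add atoms: none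
Why: Bromine–lithium exchange gives the configurationally stable cis-2-alkoxyvinyllithium, and the organocerium reagent adds 1,2 to the enolisable enone; attack from the face opposite the cis-disposed isopropenyl and silyloxy groups should give the trans-dialkenyl carbinol (C6 S).

Step 11
Reactants: 15 (1S,4S,6S)-3-[(tert-butyldiphenylsilyloxy)methyl]-1-[(Z)-2-(4-methoxybenzyloxy)ethenyl]-6-(prop-1-en-2-yl)-4-(triethylsilyloxy)cyclohex-2-en-1-ol
Product: 18 ethyl 15-(tert-butyldiphenylsilyloxy)-8β-(4-methoxybenzyloxy)-6-oxo-3β-(triethylsilyloxy)-7αH-13-norgermacra-1(10)E,4Z-dien-12-oate, via potassium alkoxide 16 (not isolated), via potassium enolate 17 (not isolated)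
Conditions: KN(SiMe3)2 (1.2 equiv), 18-crown-6 (1.5 equiv), THF, −40 → 0 °C; then −78 °C, ICH2CO2Et (3 equiv); pH 7 buffer
Reagents that add atoms: ethyl iodoacetate, CCOC(=O)CI
Why: Deprotonation gives alkoxide 16, whose doubly allylic C1–C6 bond is weakened by the oxyanion, so the [3,3] shift (anionic oxy-Cope rearrangement, the established ring expansion of trans-1,2-dialkenylcyclohexanols to (E)-cyclodec-5-enones with trapping of the enolate in the same flask) should run below room temperature. The ten-membered ring is closed by ring expansion and not by cyclisation: C8–C9 forms between the enol ether terminus and the isopropenyl CH2 while the ring bond C1–C6 breaks, through a chair transition state trans-fused to the cyclohexene with C2 and C5 equatorial. Equatorial C2 gives the E C1=C10 bond, and C4=C5 is carried over from the six-membered ring and is therefore Z. C8 is set by chirality transfer from C1: with 1S and the Z enol ether the benzyloxy group sits axial in the chair and C8 should emerge as 8β (R); any C6 epimer of 15 converges on the same centre because C6 becomes sp2. Enolate 17 is planar-chiral, its inner face being covered by the C1=C10 bond, so the iodoacetate should attack C7 from the outer face, which gives 7αH (R) with the new arm syn to the 8β-oxygen as in the target. The selectivity the step needs is C-alkylation without loss of the C8 alkoxide; a crown-separated potassium enolate, a soft iodide electrophile and a quench at −78 °C are chosen for this, and C3 is not touched.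

Step 12
Reactants: 18 ethyl 15-(tert-butyldiphenylsilyloxy)-8β-(4-methoxybenzyloxy)-6-oxo-3β-(triethylsilyloxy)-7αH-13-norgermacra-1(10)E,4Z-dien-12-oate
Product: 20 15-(tert-butyldiphenylsilyloxy)-3β-hydroxy-8β-(4-methoxybenzyloxy)-13-norgermacra-1(10)E,4Z-dien-12,6α-olide, via hydroxy ester 19 (not isolated)
Conditions: NaBH4, CeCl3·7H2O, MeOH, −78 °C; then PPTS, MeOH, 40 °C
Reagents that add atoms: none
Why: Luche 1,2-reduction of the Z enone; with the ring bond C7–C8 held near the carbonyl plane the C7 acetate arm stands perpendicular to it, so hydride should enter anti to the arm (Felkin–Anh sense) and give the 6α-alcohol with H6 and H7 gauche as in heliangolides. Mild acid then removes the triethylsilyl group and closes the trans γ-lactone, which can only form on O6 because O8 is still an ether.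

Step 13
Reactants: 20 15-(tert-butyldiphenylsilyloxy)-3β-hydroxy-8β-(4-methoxybenzyloxy)-13-norgermacra-1(10)E,4Z-dien-12,6α-olide
Product: 24 15-(tert-butyldiphenylsilyloxy)-3β-hydroxy-8β-(4-methoxybenzyloxy)germacra-1(10)E,4Z,11(13)-trien-12,6α-olide, via dilithium enolate 21 (not isolated), via Mannich base 22 (not isolated), via methiodide 23 (not isolated)
Conditions: LiN(i-Pr)2 (2.5 equiv), THF, −78 °C; CH2=NMe2+ I−, −78 °C → rt; then MeI, CH2Cl2/MeOH, rt; then aq. NaHCO3, rt
Reagents that add atoms: N,N-dimethylmethyleneiminium iodide (Eschenmoser's salt), C=[N+](C)C.[I-]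
Why: Standard α-methylenation of a γ-lactone by aminomethylation of the enolate, quaternisation and elimination; the free C3 hydroxyl rides through as its alkoxide, and no ester that the base could attack is present yet.

Step 14
Reactants: 24 15-(tert-butyldiphenylsilyloxy)-3β-hydroxy-8β-(4-methoxybenzyloxy)germacra-1(10)E,4Z,11(13)-trien-12,6α-olide
Product: 25 3β-acetoxy-15-(tert-butyldiphenylsilyloxy)-8β-(4-methoxybenzyloxy)germacra-1(10)E,4Z,11(13)-trien-12,6α-olide
Conditions: Ac2O, pyridine, DMAP (cat.), CH2Cl2, 0 °C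
Reagents that add atoms: acetic anhydride, CC(=O)OC(C)=O
Why: Acetylation of the only free hydroxyl.

Step 15
Reactants: 25 3β-acetoxy-15-(tert-butyldiphenylsilyloxy)-8β-(4-methoxybenzyloxy)germacra-1(10)E,4Z,11(13)-trien-12,6α-olide
Product: 26 3β-acetoxy-15-(tert-butyldiphenylsilyloxy)-8β-hydroxygermacra-1(10)E,4Z,11(13)-trien-12,6α-olide
Conditions: DDQ, CH2Cl2/pH 7 buffer 10:1, 0 °C
Reagents that add atoms: none
Why: Oxidative cleavage of the 4-methoxybenzyl ether under neutral conditions, which leaves the esters, the silyl ether and the olefins alone.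

Step 16
Reactants: 26 3β-acetoxy-15-(tert-butyldiphenylsilyloxy)-8β-hydroxygermacra-1(10)E,4Z,11(13)-trien-12,6α-olide
Product: 27 3β-acetoxy-15-(tert-butyldiphenylsilyloxy)-8β-(methacryloyloxy)germacra-1(10)E,4Z,11(13)-trien-12,6α-olide
Conditions: methacrylic anhydride, Et3N, DMAP, CH2Cl2, 0 °C → rt
Reagents that add atoms: methacrylic anhydride, CC(=C)C(=O)OC(=O)C(C)=C
Why: DMAP-catalysed acylation of the single free secondary hydroxyl.

Step 17
Reactants: 27 3β-acetoxy-15-(tert-butyldiphenylsilyloxy)-8β-(methacryloyloxy)germacra-1(10)E,4Z,11(13)-trien-12,6α-olide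
Product: 28 3β-acetoxy-15-hydroxy-8β-(methacryloyloxy)germacra-1(10)E,4Z,11(13)-trien-12,6α-olide
Conditions: HF·pyridine, pyridine, THF, 0 °C → rt
Reagents that add atoms: none
Why: Buffered acidic fluoride removes the primary silyl ether without the basic conditions that would move the acetate from O3 to O15 or add to the Michael acceptors; the step is placed before the epoxide exists.

Step 18
Reactants: 28 3β-acetoxy-15-hydroxy-8β-(methacryloyloxy)germacra-1(10)E,4Z,11(13)-trien-12,6α-olide
Product: 29 3β-acetoxy-1β,10α-epoxy-15-hydroxy-8β-(methacryloyloxy)germacra-4Z,11(13)-dien-12,6α-olide (CNP0319155.1)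
Conditions: mCPBA, NaHCO3, CH2Cl2, −20 → 0 °C
Reagents that add atoms: 3-chloroperoxybenzoic acid, OOC(=O)c1cccc(Cl)c1
Why: Prilezhaev epoxidation of the strained, electron-rich E C1=C10 bond; C4=C5 is deactivated by three allylic oxygens and the two acrylate-type olefins are inert. Peripheral attack on the outer face of the olefin should give the 1β,10α (1R,10R) trans epoxide.

## Compound list

1 | 2-hydroxy-5-methoxybenzaldehyde | COc1ccc(O)c(C=O)c1 | starting material
2 | 2-(hydroxymethyl)-4-methoxyphenol | COc1ccc(O)c(CO)c1 | intermediate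
3 | 2-(hydroxymethyl)-4,4-dimethoxycyclohexa-2,5-dien-1-one | COC1(OC)C=CC(=O)C(CO)=C1 | intermediate
4 | 2-[(tert-butyldiphenylsilyloxy)methyl]-4,4-dimethoxycyclohexa-2,5-dien-1-one | COC1(OC)C=CC(=O)C(CO[Si](c2ccccc2)(c2ccccc2)C(C)(C)C)=C1 | intermediate
5 | (5S)-2-[(tert-butyldiphenylsilyloxy)methyl]-4,4-dimethoxy-5-(prop-1-en-2-yl)cyclohex-2-en-1-one | COC1(OC)C=C(CO[Si](c2ccccc2)(c2ccccc2)C(C)(C)C)C(=O)C[C@H]1C(C)=C | intermediate
6 | (1S,5S)-2-[(tert-butyldiphenylsilyloxy)methyl]-4,4-dimethoxy-5-(prop-1-en-2-yl)cyclohex-2-en-1-ol | COC1(OC)C=C(CO[Si](c2ccccc2)(c2ccccc2)C(C)(C)C)[C@@H](O)C[C@H]1C(C)=C | intermediate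
7 | tert-butyl{[(4S,6S)-3,3-dimethoxy-4-(prop-1-en-2-yl)-6-(triethylsilyloxy)cyclohex-1-en-1-yl]methoxy}diphenylsilane | COC1(OC)C=C(CO[Si](c2ccccc2)(c2ccccc2)C(C)(C)C)[C@@H](O[Si](CC)(CC)CC)C[C@H]1C(C)=C | intermediate
8 | (4S,6S)-3-[(tert-butyldiphenylsilyloxy)methyl]-6-(prop-1-en-2-yl)-4-(triethylsilyloxy)cyclohex-2-en-1-one | O=C1C=C(CO[Si](c2ccccc2)(c2ccccc2)C(C)(C)C)[C@@H](O[Si](CC)(CC)CC)C[C@H]1C(C)=C | intermediate
9 | 4-methoxybenzyl alcohol | COc1ccc(CO)cc1 | starting material
10 | 4-methoxybenzyl vinyl ether | C=COCc1ccc(OC)cc1 | intermediate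
11 | 1,2-dibromoethyl 4-methoxybenzyl ether (racemic, not isolated) | BrCC(Br)OCc1ccc(OC)cc1 | intermediate
12 | (Z)-1-bromo-2-(4-methoxybenzyloxy)ethene | Br/C=C\OCc1ccc(OC)cc1 | intermediate
13 | (Z)-2-(4-methoxybenzyloxy)vinyllithium (not isolated) | [Li]/C=C\OCc1ccc(OC)cc1 | intermediate
14 | dichloro[(Z)-2-(4-methoxybenzyloxy)vinyl]cerium (not isolated) | Cl[Ce](Cl)/C=C\OCc1ccc(OC)cc1 | intermediate
15 | (1S,4S,6S)-3-[(tert-butyldiphenylsilyloxy)methyl]-1-[(Z)-2-(4-methoxybenzyloxy)ethenyl]-6-(prop-1-en-2-yl)-4-(triethylsilyloxy)cyclohex-2-en-1-ol | O[C@@]1(/C=C\OCc2ccc(OC)cc2)C=C(CO[Si](c2ccccc2)(c2ccccc2)C(C)(C)C)[C@@H](O[Si](CC)(CC)CC)C[C@H]1C(C)=C | intermediate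
16 | potassium alkoxide of 15 (not isolated) | [K+].[O-][C@@]1(/C=C\OCc2ccc(OC)cc2)C=C(CO[Si](c2ccccc2)(c2ccccc2)C(C)(C)C)[C@@H](O[Si](CC)(CC)CC)C[C@H]1C(C)=C | intermediate
17 | potassium 6,7-enolate of the ring-expanded ketone: 15-(tert-butyldiphenylsilyloxy)-8β-(4-methoxybenzyloxy)-3β-(triethylsilyloxy)-11,12,13-trinorgermacra-1(10)E,4Z,6-trien-6-olate (not isolated) | [K+].C1/C=C(\C)C[C@@H](OCc2ccc(OC)cc2)/C=C([O-])/C=C(CO[Si](c2ccccc2)(c2ccccc2)C(C)(C)C)\[C@H]1O[Si](CC)(CC)CC | intermediate
18 | ethyl 15-(tert-butyldiphenylsilyloxy)-8β-(4-methoxybenzyloxy)-6-oxo-3β-(triethylsilyloxy)-7αH-13-norgermacra-1(10)E,4Z-dien-12-oate | COc1ccc(CO[C@@H]2C/C(C)=C/C[C@H](O[Si](CC)(CC)CC)/C(CO[Si](c3ccccc3)(c3ccccc3)C(C)(C)C)=C\C(=O)[C@@H]2CC(=O)OCC)cc1 | intermediate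
19 | ethyl 15-(tert-butyldiphenylsilyloxy)-6α-hydroxy-8β-(4-methoxybenzyloxy)-3β-(triethylsilyloxy)-7αH-13-norgermacra-1(10)E,4Z-dien-12-oate (not isolated) | COc1ccc(CO[C@@H]2C/C(C)=C/C[C@H](O[Si](CC)(CC)CC)/C(CO[Si](c3ccccc3)(c3ccccc3)C(C)(C)C)=C\[C@@H](O)[C@@H]2CC(=O)OCC)cc1 | intermediate
20 | 15-(tert-butyldiphenylsilyloxy)-3β-hydroxy-8β-(4-methoxybenzyloxy)-13-norgermacra-1(10)E,4Z-dien-12,6α-olide | COc1ccc(CO[C@@H]2C/C(C)=C/C[C@H](O)/C(CO[Si](c3ccccc3)(c3ccccc3)C(C)(C)C)=C\[C@H]3OC(=O)C[C@@H]32)cc1 | intermediate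
21 | dilithium 3-alkoxide 12-enolate of 20 (not isolated) | [Li+].[Li+].COc1ccc(CO[C@@H]2C/C(C)=C/C[C@H]([O-])/C(CO[Si](c3ccccc3)(c3ccccc3)C(C)(C)C)=C\[C@H]3OC([O-])=C[C@@H]32)cc1 | intermediate
22 | 13-(dimethylamino) derivative of the saturated lactone (Mannich base, C11 epimers, not isolated) | COc1ccc(CO[C@@H]2C/C(C)=C/C[C@H](O)/C(CO[Si](c3ccccc3)(c3ccccc3)C(C)(C)C)=C\[C@H]3OC(=O)C(CN(C)C)[C@@H]32)cc1 | intermediate
23 | trimethylammonium iodide of 22 (not isolated) | [I-].COc1ccc(CO[C@@H]2C/C(C)=C/C[C@H](O)/C(CO[Si](c3ccccc3)(c3ccccc3)C(C)(C)C)=C\[C@H]3OC(=O)C(C[N+](C)(C)C)[C@@H]32)cc1 | intermediate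
24 | 15-(tert-butyldiphenylsilyloxy)-3β-hydroxy-8β-(4-methoxybenzyloxy)germacra-1(10)E,4Z,11(13)-trien-12,6α-olide | COc1ccc(CO[C@@H]2C/C(C)=C/C[C@H](O)/C(CO[Si](c3ccccc3)(c3ccccc3)C(C)(C)C)=C\[C@H]3OC(=O)C(=C)[C@@H]32)cc1 | intermediate
25 | 3β-acetoxy-15-(tert-butyldiphenylsilyloxy)-8β-(4-methoxybenzyloxy)germacra-1(10)E,4Z,11(13)-trien-12,6α-olide | COc1ccc(CO[C@@H]2C/C(C)=C/C[C@H](OC(C)=O)/C(CO[Si](c3ccccc3)(c3ccccc3)C(C)(C)C)=C\[C@H]3OC(=O)C(=C)[C@@H]32)cc1 | intermediate
26 | 3β-acetoxy-15-(tert-butyldiphenylsilyloxy)-8β-hydroxygermacra-1(10)E,4Z,11(13)-trien-12,6α-olide | O[C@@H]1C/C(C)=C/C[C@H](OC(C)=O)/C(CO[Si](c2ccccc2)(c2ccccc2)C(C)(C)C)=C\[C@H]2OC(=O)C(=C)[C@@H]21 | intermediate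
27 | 3β-acetoxy-15-(tert-butyldiphenylsilyloxy)-8β-(methacryloyloxy)germacra-1(10)E,4Z,11(13)-trien-12,6α-olide | C=C(C)C(=O)O[C@@H]1C/C(C)=C/C[C@H](OC(C)=O)/C(CO[Si](c2ccccc2)(c2ccccc2)C(C)(C)C)=C\[C@H]2OC(=O)C(=C)[C@@H]21 | intermediate
28 | 3β-acetoxy-15-hydroxy-8β-(methacryloyloxy)germacra-1(10)E,4Z,11(13)-trien-12,6α-olide | C=C(C)C(=O)O[C@@H]1C/C(C)=C/C[C@H](OC(C)=O)/C(CO)=C\[C@H]2OC(=O)C(=C)[C@@H]21 | intermediate
29 | (1R,3S,4Z,6R,7R,8R,10R)-3-acetoxy-1,10-epoxy-15-hydroxy-8-(methacryloyloxy)germacra-4,11(13)-dien-12,6-olide (CNP0319155.1) | C=C(C)C(=O)O[C@@H]1C[C@@]2(C)O[C@@H]2C[C@H](OC(C)=O)/C(CO)=C\[C@H]2OC(=O)C(=C)[C@@H]21 | target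

## Step count and least certain steps

Total step count: 18. Longest linear sequence: 16 steps (steps 1–7 and 10–18); the vinyl bromide branch has 2 steps (8 and 9).

Step 11 (key step). The most likely failure is loss of the C8 oxygen: the β-alkoxy enolate 17 can expel 4-methoxybenzyl oxide (E1cB) while the rearrangement is still running, because the axial C8–O bond is partly aligned with the enolate π system. Two lesser failures are a boat transition state, which would scramble C8, and rotation of the enolate through the ring before alkylation, which would erode the facial selectivity at C7. The fallback sets out from 15 and comes back at 18, and it puts the C8 oxygen in after the ring expansion: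
- The elimination is driven to completion (KN(SiMe3)2, 18-crown-6, THF, 0 °C → rt) to give the cross-conjugated dienone F1.
- Copper-catalysed conjugate borylation (CuCl, NaOt-Bu, a chiral ferrocenyl bisphosphine, B2pin2, MeOH) at the less substituted enone terminus C8 should give, under ligand control, the 8β-boronate F2.
- NaBO3·4H2O oxidises it with retention to the β-hydroxy ketone F3.
- 4-Methoxybenzyl trichloroacetimidate with La(OTf)3 gives the ether F4.
- Kinetic deprotonation at C7 with LiN(i-Pr)2 at −78 °C, where lithium β-alkoxy enolates are stable, and alkylation with ethyl iodoacetate lead to 18.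

Step 4. The alkenyl transfer to the hindered carbon next to the ketal may be slow, the facial selectivity may be poor on this 2-substituted dienone, and loss of methanol with aromatisation can compete on heating. The fallback sets out from 4 and comes back at 6:
- Copper-catalysed addition of isopropenylmagnesium bromide (CuBr·SMe2, Me3SiCl, THF, −78 °C) gives the racemic adduct F5.
- Luche reduction gives the racemic cis alcohol F6.
- A lipase-catalysed acylation with vinyl acetate (lipase from Burkholderia cepacia) should convert the (1R,5R) enantiomer into the acetate F7 and leave 6, which is separated and carried on.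

Step 10. Ketone 8 has a doubly activated proton at C1, so enolisation instead of addition is the main risk; the vinyllithium 13 can also fragment to acetylene and alkoxide if it warms. The fallback sets out from 9 and 8 and comes back at 15:
- Alcohol 9 is converted (KH, trichloroethylene) into the dichlorovinyl ether F8.
- n-BuLi (2.2 equiv, −78 °C) turns F8 into the lithium alkoxyacetylide F9, a less basic and thermally robust nucleophile.
- Addition of F9 to 8 gives the alkynyl carbinol F10.
- cis-Semihydrogenation of the ynol ether (H2, Pd/CaCO3 poisoned with Pb(OAc)2, quinoline) gives 15 with the Z enol ether.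

Step 12. Hydride may be delivered to the other face of the C6 carbonyl if the ring folds so that the C1=C10 bond, and not the C7 arm, shields the carbonyl; this gives the 6β-alcohol and from it the cis lactone. The fallback sets out from 18 and comes back at 20, and it sets C6 by inversion instead of by reduction:
- The reduction is run without the acid treatment and gives the 6β-hydroxy ester F11.
- LiOH hydrolyses the ester to the hydroxy acid F12.
- Mitsunobu lactonisation (PPh3, DIAD) closes the trans lactone with inversion at C6 to give the silylated lactone F13.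
- PPTS in MeOH gives 20.

Step 18. Peracid may attack the other face of C1=C10 if the olefin plane rotates in the lactone conformer, and traces of acid may open the epoxide transannularly. The fallback sets out from 28 and comes back at 29, and it delivers the oxygen to the face opposite the one an electrophile attacks first:
- N-Bromosuccinimide in aqueous THF gives the bromohydrin F14: bromonium formation on the peripheral face and water at the tertiary C10 from the other face.
- K2CO3 in MeCN closes the epoxide by displacement of bromide at C1, which places the oxygen on the face opposite to the one the peracid would have used.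

## Further compounds

F1 | step 11 | 15-(tert-butyldiphenylsilyloxy)-3β-(triethylsilyloxy)-11,12,13-trinorgermacra-1(10)E,4Z,7E-trien-6-one | C1/C=C(\C)C/C=C/C(=O)/C=C(CO[Si](c2ccccc2)(c2ccccc2)C(C)(C)C)\[C@H]1O[Si](CC)(CC)CC
F2 | step 11 | 8β-(4,4,5,5-tetramethyl-1,3,2-dioxaborolan-2-yl)-15-(tert-butyldiphenylsilyloxy)-3β-(triethylsilyloxy)-11,12,13-trinorgermacra-1(10)E,4Z-dien-6-one | C1/C=C(\C)C[C@@H](B2OC(C)(C)C(C)(C)O2)CC(=O)/C=C(CO[Si](c2ccccc2)(c2ccccc2)C(C)(C)C)\[C@H]1O[Si](CC)(CC)CC
F3 | step 11 | 15-(tert-butyldiphenylsilyloxy)-8β-hydroxy-3β-(triethylsilyloxy)-11,12,13-trinorgermacra-1(10)E,4Z-dien-6-one | C1/C=C(\C)C[C@@H](O)CC(=O)/C=C(CO[Si](c2ccccc2)(c2ccccc2)C(C)(C)C)\[C@H]1O[Si](CC)(CC)CC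
F4 | step 11 | 15-(tert-butyldiphenylsilyloxy)-8β-(4-methoxybenzyloxy)-3β-(triethylsilyloxy)-11,12,13-trinorgermacra-1(10)E,4Z-dien-6-one | C1/C=C(\C)C[C@@H](OCc2ccc(OC)cc2)CC(=O)/C=C(CO[Si](c2ccccc2)(c2ccccc2)C(C)(C)C)\[C@H]1O[Si](CC)(CC)CC
F5 | step 4 | racemic 2-[(tert-butyldiphenylsilyloxy)methyl]-4,4-dimethoxy-5-(prop-1-en-2-yl)cyclohex-2-en-1-one | COC1(OC)C=C(CO[Si](c2ccccc2)(c2ccccc2)C(C)(C)C)C(=O)CC1C(C)=C
F6 | step 4 | racemic cis-2-[(tert-butyldiphenylsilyloxy)methyl]-4,4-dimethoxy-5-(prop-1-en-2-yl)cyclohex-2-en-1-ol (both enantiomers) | COC1(OC)C=C(CO[Si](c2ccccc2)(c2ccccc2)C(C)(C)C)[C@@H](O)C[C@H]1C(C)=C.COC1(OC)C=C(CO[Si](c2ccccc2)(c2ccccc2)C(C)(C)C)[C@H](O)C[C@@H]1C(C)=C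
F7 | step 4 | (1R,5R)-2-[(tert-butyldiphenylsilyloxy)methyl]-4,4-dimethoxy-5-(prop-1-en-2-yl)cyclohex-2-en-1-yl acetate | COC1(OC)C=C(CO[Si](c2ccccc2)(c2ccccc2)C(C)(C)C)[C@H](OC(C)=O)C[C@@H]1C(C)=C
F8 | step 10 | (E)-1,2-dichlorovinyl 4-methoxybenzyl ether | Cl/C=C(/Cl)OCc1ccc(OC)cc1
F9 | step 10 | lithium (4-methoxybenzyloxy)acetylide | [Li]C#COCc1ccc(OC)cc1
F10 | step 10 | (1S,4S,6S)-3-[(tert-butyldiphenylsilyloxy)methyl]-1-[(4-methoxybenzyloxy)ethynyl]-6-(prop-1-en-2-yl)-4-(triethylsilyloxy)cyclohex-2-en-1-ol | O[C@@]1(C#COCc2ccc(OC)cc2)C=C(CO[Si](c2ccccc2)(c2ccccc2)C(C)(C)C)[C@@H](O[Si](CC)(CC)CC)C[C@H]1C(C)=C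
F11 | step 12 | ethyl 15-(tert-butyldiphenylsilyloxy)-6β-hydroxy-8β-(4-methoxybenzyloxy)-3β-(triethylsilyloxy)-7αH-13-norgermacra-1(10)E,4Z-dien-12-oate | COc1ccc(CO[C@@H]2C/C(C)=C/C[C@H](O[Si](CC)(CC)CC)/C(CO[Si](c3ccccc3)(c3ccccc3)C(C)(C)C)=C\[C@H](O)[C@@H]2CC(=O)OCC)cc1
F12 | step 12 | 15-(tert-butyldiphenylsilyloxy)-6β-hydroxy-8β-(4-methoxybenzyloxy)-3β-(triethylsilyloxy)-7αH-13-norgermacra-1(10)E,4Z-dien-12-oic acid | COc1ccc(CO[C@@H]2C/C(C)=C/C[C@H](O[Si](CC)(CC)CC)/C(CO[Si](c3ccccc3)(c3ccccc3)C(C)(C)C)=C\[C@H](O)[C@@H]2CC(=O)O)cc1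
F13 | step 12 | 15-(tert-butyldiphenylsilyloxy)-8β-(4-methoxybenzyloxy)-3β-(triethylsilyloxy)-13-norgermacra-1(10)E,4Z-dien-12,6α-olide | COc1ccc(CO[C@@H]2C/C(C)=C/C[C@H](O[Si](CC)(CC)CC)/C(CO[Si](c3ccccc3)(c3ccccc3)C(C)(C)C)=C\[C@H]3OC(=O)C[C@@H]32)cc1
F14 | step 18 | 3β-acetoxy-1α-bromo-10α,15-dihydroxy-8β-(methacryloyloxy)germacra-4Z,11(13)-dien-12,6α-olide | C=C(C)C(=O)O[C@@H]1C[C@@](C)(O)[C@@H](Br)C[C@H](OC(C)=O)/C(CO)=C\[C@H]2OC(=O)C(=C)[C@@H]21
A1 | alternative 1 | seco-aldehyde: methyl ester of the 6,7-seco-germacratrienoic acid with C6 aldehyde, (Z)-C7=C11 bearing CH2Br, 3β-OTBS, 8β-OPMB and 15-OTBDPS | O=C/C=C(CO[Si](c1ccccc1)(c1ccccc1)C(C)(C)C)\[C@@H](O[Si](C)(C)C(C)(C)C)C/C=C(\C)C[C@@H](OCc1ccc(OC)cc1)/C=C(\CBr)C(=O)OC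
A2 | alternative 2 | thirteen-membered diallyl ether (O between C6 and C13, C7=C11 Z, C12 as CH2OMOM, 3β-OTBS, 8β-OPMB, 15-OTBDPS) | O1C/C(COCOC)=C/[C@H](OCc2ccc(OC)cc2)C/C(C)=C/C[C@H](O[Si](C)(C)C(C)(C)C)/C(CO[Si](c2ccccc2)(c2ccccc2)C(C)(C)C)=C\C1
A3 | alternative 3 | 1,10-seco diene: 6α,12-lactone carrying the C2–C1 allyl terminus and the C9–C10 methallyl terminus (3β-OTBS, 8β-OPMB, 15-OTBDPS) | C=CC[C@H](O[Si](C)(C)C(C)(C)C)/C(CO[Si](c1ccccc1)(c1ccccc1)C(C)(C)C)=C\[C@H]1OC(=O)C[C@@H]1[C@H](OCc1ccc(OC)cc1)CC(C)=C
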